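**Plan**

- Numbering: abietane C1–C20 for rings A (C1–C5, C10), B (C5–C10) and C (C8, C9, C11–C14); ring D is C8–C4′H2–C3′H=C2′(R)–C1′H2–C9, with R = 4-methylpent-3-enyl.
- Cuts: C2′=C3′ and C4′–C8 of ring D together (a two-carbon vinylphosphonium unit stitched between C8 and a side-chain ketone at C2′); then C9–C1′ (conjugate addition); the C6–C8 bond of the formyl cyclopentane (reverse semipinacol to a C7-keto six-membered ring B); the quinone carbonyls (back to aryl methyl ethers); C10–C9 and C4–C5 (cationic bicyclization); C6–C7 (benzyl–geranyl coupling).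
- Forward: arene; rings A and B by polyene cyclization; C7 ketone and ring C quinone; side chain on C9; ring D by the key annulation; contraction of ring B with C7 leaving the ring as the formyl carbon; O-demethylation.
- Enabling feature: in the precursor C8 lies between the C7 carbonyl (ring B) and the C14 carbonyl (ring C), so it is the one readily enolized carbon, and the ketone C2′ hangs from the neighbouring C9 four atoms away. The same C7 carbonyl first makes C9 the Michael terminus of the quinone and is finally expelled from ring B.
- Stereochemistry: C10 and C5 come from the enantioselective bicyclization; C9 and C8 are relayed from the axial C20 methyl (both new bonds enter on the α-face); the formyl-bearing carbon is set by the stereospecific 1,2-shift and is the more stable epimer.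

Key step: step 10

Assumption: the (R)-binaphthol-derived acid is taken to give the (5S,10S) series (its antipode is used if the sense proves opposite).

**Route**

Step 1
Reactants: 1 1,2,4-trimethoxybenzene; 2 acetone
Product: 4 2-(2,3,6-trimethoxyphenyl)propan-2-ol, via aryllithium 3 (not isolated)
Conditions: n-BuLi, THF, 0 °C; then 2, −78 °C → rt; H2O
Reagents that add atoms: none
Why: Directed ortho-lithiation takes place at the ring position flanked by two methoxy groups, and the aryllithium adds to the ketone (1,2-addition of an organolithium).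

Step 2
Reactants: 4 2-(2,3,6-trimethoxyphenyl)propan-2-ol
Product: 5 2-isopropyl-1,3,4-trimethoxybenzene
Conditions: Et3SiH, CF3CO2H, CH2Cl2, 0 °C → rt
Reagents that add atoms: none
Why: Ionic hydrogenation, in which the acid ionizes the tertiary benzylic alcohol to a cation stabilized by two ortho methoxy groups and the silane delivers hydride.

Step 3
Reactants: 5 2-isopropyl-1,3,4-trimethoxybenzene
Product: 6 1-(chloromethyl)-3-isopropyl-2,4,5-trimethoxybenzene
Conditions: (CH2O)n, conc. HCl, AcOH, 0 °C → rt
Reagents that add atoms: formaldehyde (as paraformaldehyde), C=O; hydrogen chloride, Cl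
Why: Blanc chloromethylation (electrophilic aromatic substitution) at the free position that is ortho to one methoxy group and para to another, the more activated of the two open sites.

Step 4
Reactants: 6 1-(chloromethyl)-3-isopropyl-2,4,5-trimethoxybenzene; 7 geranyl chloride
Product: 9 1-[(3E)-4,8-dimethylnona-3,7-dien-1-yl]-3-isopropyl-2,4,5-trimethoxybenzene, via benzylic Grignard reagent 8 (not isolated)
Conditions: Mg, THF, 0 °C; then 7, Li2CuCl4 (cat.), THF, −20 °C → rt
Reagents that add atoms: none
Why: Copper-catalysed coupling of a benzylic Grignard reagent with an allylic chloride at its primary carbon, which keeps the E-trisubstituted alkene.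

Step 5
Reactants: 9 1-[(3E)-4,8-dimethylnona-3,7-dien-1-yl]-3-isopropyl-2,4,5-trimethoxybenzene
Product: 10 (5S,10S)-11,12,14-trimethoxyabieta-8,11,13-triene
Conditions: SnCl4, (R)-2-(2-fluorobenzyloxy)-2′-hydroxy-1,1′-binaphthyl, toluene, −78 °C; then CF3CO2H, SnCl4, i-PrNO2, −78 °C
Reagents that add atoms: none
Why: Enantioselective cationic polyene bicyclization by a chiral Lewis acid-assisted Brønsted acid, in which face-selective protonation of the terminal alkene fixes C5 and C10, the chair–chair fold of the E-alkene gives the trans A/B fusion, and Friedel–Crafts closure occurs at the only free arene position next to the chain.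

Step 6
Reactants: 10 (5S,10S)-11,12,14-trimethoxyabieta-8,11,13-triene
Product: 11 11,12,14-trimethoxyabieta-8,11,13-trien-7-one
Conditions: CrO3, AcOH/H2O, rt
Reagents that add atoms: chromium trioxide, O=[Cr](=O)=O
Why: Benzylic oxidation by hexavalent chromium at C7, the secondary benzylic position para to the C12 methoxy group, the twisted isopropyl methine being slower to react.

Step 7
Reactants: 11 11,12,14-trimethoxyabieta-8,11,13-trien-7-one
Product: 12 12-methoxyabieta-8,12-diene-7,11,14-trione
Conditions: (NH4)2Ce(NO3)6, MeCN/H2O, 0 °C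
Reagents that add atoms: water, O
Why: Oxidative demethylation of the para-related C11 and C14 methyl ethers by tetravalent cerium gives the p-quinone and leaves the C12 methyl ether as a vinylogous ester.

Step 8
Reactants: 13 6-methylhept-5-en-2-one
Product: 14 trimethyl[(6-methylhepta-1,5-dien-2-yl)oxy]silane
Conditions: LiN(i-Pr)2, THF, −78 °C; then Me3SiCl
Reagents that add atoms: chlorotrimethylsilane, C[Si](C)(C)Cl
Why: Kinetic deprotonation of the methyl ketone at its methyl group and O-silylation give the less substituted silyl enol ether.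

Step 9
Reactants: 12 12-methoxyabieta-8,12-diene-7,11,14-trione; 14 trimethyl[(6-methylhepta-1,5-dien-2-yl)oxy]silane
Product: 15 7-hydroxy-12-methoxy-9α-(6-methyl-2-oxohept-5-en-1-yl)abieta-7,12-diene-11,14-dione
Conditions: Me3SiOTf (cat.), CH2Cl2, −78 °C; then 1 M HCl, THF, 0 °C
Reagents that add atoms: none
Why: Mukaiyama–Michael addition to an acylquinone, in which C9 is the β-carbon of both the C7 and the C14 carbonyl so that the silyl enol ether adds there and not at C8, from the α-face opposite the axial C20 methyl, which sets the C9 quaternary stereocenter and leaves C8 as a stabilized diketone enol.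

Step 10
Reactants: 15 7-hydroxy-12-methoxy-9α-(6-methyl-2-oxohept-5-en-1-yl)abieta-7,12-diene-11,14-dione; 16 vinyltriphenylphosphonium bromide
Product: 18 12-methoxy-8α,9α-[2-(4-methylpent-3-en-1-yl)but-2-ene-1,4-diyl]abiet-12-ene-7,11,14-trione, via phosphorus ylide 17 (not isolated)
Conditions: Cs2CO3, MeCN, rt → 60 °C
Reagents that add atoms: none
Why: Cs2CO3 removes the C8 proton of the 7,14-diketone, the enolate adds through C8 to the β-carbon (C4′) of the vinylphosphonium salt, and the resulting ylide 17 attacks the side-chain ketone C2′ through its carbanion C3′, the oxaphosphetane collapsing to Ph3PO and the C2′=C3′ bond. The closest known reaction is the vinylphosphonium Michael–Wittig annulation (Schweizer annulation) of β-dicarbonyl enolates that carry a remote ketone, the C-alkylation resembling the Michael stage of a Robinson annulation of a 2-substituted 1,3-dione. Ring D closes in the Wittig stage by 6-exo-trig attack of the ylide carbon on the C2′ carbonyl. The new quaternary stereocenter C8 is controlled by the axial C20 methyl, which blocks the β-face, so C4′ enters α and cis to C1′ on C9, the only arrangement from which ring D can close. The step needs site-selective enolization, secured because only C8–H lies between two carbonyls so that the side-chain ketone stays an electrophile, and carbon rather than oxygen alkylation, favoured by the soft acceptor and by the irreversible Wittig exit of the C-adduct. It also needs the ylide to choose C2′, an unhindered dialkyl ketone reached through a six-membered transition state, over the conjugated and neopentyl C11 carbonyl, while C7 and C14 would require four-membered rings.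

Step 11
Reactants: 18 12-methoxy-8α,9α-[2-(4-methylpent-3-en-1-yl)but-2-ene-1,4-diyl]abiet-12-ene-7,11,14-trione
Product: 20 6α-bromo-12-methoxy-8α,9α-[2-(4-methylpent-3-en-1-yl)but-2-ene-1,4-diyl]abiet-12-ene-7,11,14-trione, via trimethylsilyl enol ether 19 (not isolated)
Conditions: Me3SiOTf, Et3N, CH2Cl2, 0 °C; then NBS, THF, −78 °C
Reagents that add atoms: N-bromosuccinimide, O=C1CCC(=O)N1Br
Why: α-Bromination of a ketone through its silyl enol ether, where enolization is possible only toward C6 because C8 is quaternary, and bromine enters on the α-face because the β-face of C6 is screened by the C19 and C20 methyl groups, giving the equatorial 6α-bromide.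

Step 12
Reactants: 20 6α-bromo-12-methoxy-8α,9α-[2-(4-methylpent-3-en-1-yl)but-2-ene-1,4-diyl]abiet-12-ene-7,11,14-trione
Product: 21 6α-bromo-7α-hydroxy-12-methoxy-8α,9α-[2-(4-methylpent-3-en-1-yl)but-2-ene-1,4-diyl]abiet-12-ene-11,14-dione
Conditions: NaBH4, MeOH/CH2Cl2, −78 °C; then acetone
Reagents that add atoms: none
Why: Chemoselective 1,2-reduction by borohydride of the α-bromo ketone, the most electrophilic carbonyl (C14 is a vinylogous ester and C11 a hindered conjugated ketone), with hydride expected from the equatorial direction because the axial C1′ methylene on C9 shields the α-face, to give the axial 7α-alcohol, although either C7 epimer serves in step 13.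

Step 13
Reactants: 21 6α-bromo-7α-hydroxy-12-methoxy-8α,9α-[2-(4-methylpent-3-en-1-yl)but-2-ene-1,4-diyl]abiet-12-ene-11,14-dione
Product: 22 12-O-methyl ether of the target
Conditions: KN(SiMe3)2, THF, −78 °C → 0 °C
Reagents that add atoms: none
Why: Semipinacol ring contraction of a halohydrin, in which the alkoxide drives the C7–C8 ring bond, antiperiplanar to the equatorial C6–Br bond, onto C6 with inversion, so that C7 leaves ring B as the formyl group and C6 ends with the formyl group α (trans to C4); a stepwise retro-aldol and enolate alkylation through the same atoms would converge on the same product.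

Step 14
Reactants: 22 12-O-methyl ether of the target
Product: 23 CNP0239256.1
Conditions: LiOH, THF/H2O, rt; then 1 M HCl to pH 3, 0 °C
Reagents that add atoms: water, O
Why: Saponification of the vinylogous methyl ester by addition–elimination of hydroxide at C12 gives the enolized trione on acidification, and the basic medium keeps the formyl-bearing carbon in its more stable α configuration, that of the target.

**Compound list**

1 | 1,2,4-trimethoxybenzene | COc1ccc(OC)c(OC)c1 | starting material
2 | acetone | CC(C)=O | starting material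
3 | (2,3,6-trimethoxyphenyl)lithium | [Li]c1c(OC)ccc(OC)c1OC | intermediate (not isolated)
4 | 2-(2,3,6-trimethoxyphenyl)propan-2-ol | CC(C)(O)c1c(OC)ccc(OC)c1OC | intermediate
5 | 2-isopropyl-1,3,4-trimethoxybenzene | CC(C)c1c(OC)ccc(OC)c1OC | intermediate
6 | 1-(chloromethyl)-3-isopropyl-2,4,5-trimethoxybenzene | CC(C)c1c(OC)c(CCl)cc(OC)c1OC | intermediate
7 | geranyl chloride, (2E)-1-chloro-3,7-dimethylocta-2,6-diene | ClC/C=C(\C)CCC=C(C)C | starting material
8 | (3-isopropyl-2,4,5-trimethoxybenzyl)magnesium chloride | CC(C)c1c(OC)c(C[Mg]Cl)cc(OC)c1OC | intermediate (not isolated)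
9 | 1-[(3E)-4,8-dimethylnona-3,7-dien-1-yl]-3-isopropyl-2,4,5-trimethoxybenzene | CC(C)c1c(OC)c(CC/C=C(\C)CCC=C(C)C)cc(OC)c1OC | intermediate
10 | (5S,10S)-11,12,14-trimethoxyabieta-8,11,13-triene (trans A/B, C20 methyl β, H5 α) | CC(C)c1c(OC)c2c(c(OC)c1OC)[C@@]1(C)CCCC(C)(C)[C@@H]1CC2 | intermediate
11 | 11,12,14-trimethoxyabieta-8,11,13-trien-7-one | CC(C)c1c(OC)c2c(c(OC)c1OC)[C@@]1(C)CCCC(C)(C)[C@@H]1CC2=O | intermediate
12 | 12-methoxyabieta-8,12-diene-7,11,14-trione (acylquinone) | CC(C)C=1C(=O)C2=C(C(=O)C1OC)[C@@]1(C)CCCC(C)(C)[C@@H]1CC2=O | intermediate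
13 | 6-methylhept-5-en-2-one | CC(=O)CCC=C(C)C | starting material
14 | trimethyl[(6-methylhepta-1,5-dien-2-yl)oxy]silane | C=C(O[Si](C)(C)C)CCC=C(C)C | intermediate
15 | 7-hydroxy-12-methoxy-9α-(6-methyl-2-oxohept-5-en-1-yl)abieta-7,12-diene-11,14-dione (C7 enol form of the 7,11,14-trione; side chain on C9 trans to the C20 methyl) | CC(C)C=1C(=O)C2[C@](CC(=O)CCC=C(C)C)(C(=O)C1OC)[C@@]1(C)CCCC(C)(C)[C@@H]1CC=2O | intermediate
16 | vinyltriphenylphosphonium bromide | C=C[P+](c1ccccc1)(c1ccccc1)c1ccccc1.[Br-] | starting material
17 | ylide: 12-methoxy-9α-(6-methyl-2-oxohept-5-en-1-yl)-8α-[2-(triphenyl-λ5-phosphanylidene)ethyl]abiet-12-ene-7,11,14-trione | CC(C)C=1C(=O)[C@]2(CC=P(c3ccccc3)(c3ccccc3)c3ccccc3)[C@](CC(=O)CCC=C(C)C)(C(=O)C1OC)[C@@]1(C)CCCC(C)(C)[C@@H]1CC2=O | intermediate (not isolated)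
18 | 12-methoxy-8α,9α-[2-(4-methylpent-3-en-1-yl)but-2-ene-1,4-diyl]abiet-12-ene-7,11,14-trione (ring D on the α-face; C1′ on C9, C4′ on C8, side chain on C2′) | CC(C)C=1C(=O)[C@@]23CC=C(CCC=C(C)C)C[C@@]3(C(=O)C1OC)[C@@]1(C)CCCC(C)(C)[C@@H]1CC2=O | intermediate
19 | 7-trimethylsilyl enol ether of 18 (C6=C7) | CC(C)C=1C(=O)[C@@]23CC=C(CCC=C(C)C)C[C@@]3(C(=O)C1OC)[C@@]1(C)CCCC(C)(C)[C@@H]1C=C2O[Si](C)(C)C | intermediate (not isolated)
20 | 6α-bromo derivative of 18 (bromine equatorial) | CC(C)C=1C(=O)[C@@]23CC=C(CCC=C(C)C)C[C@@]3(C(=O)C1OC)[C@@]1(C)CCCC(C)(C)[C@@H]1[C@@H](Br)C2=O | intermediate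
21 | 6α-bromo-7α-hydroxy compound (7-alcohol of 20, hydroxyl axial) | CC(C)C=1C(=O)[C@@]23CC=C(CCC=C(C)C)C[C@@]3(C(=O)C1OC)[C@@]1(C)CCCC(C)(C)[C@@H]1[C@@H](Br)[C@H]2O | intermediate
22 | 12-O-methyl ether of the target (ring B now the cyclopentane, formyl group α on C6) | CC(C)=CCCC1=CC[C@@]23C(=O)C(C(C)C)=C(OC)C(=O)[C@]2(C1)[C@@]1(C)CCCC(C)(C)[C@@H]1[C@H]3C=O | intermediate
23 | CNP0239256.1 | CC(C)=CCCC1=CC[C@@]23C(=O)C(C(C)C)=C(O)C(=O)[C@]2(C1)[C@@]1(C)CCCC(C)(C)[C@@H]1[C@H]3C=O | target

**Step count and risks**

Total steps: 14. Longest linear sequence: 13 steps (steps 1–7 and 9–14; step 8 is a one-step side branch).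

Steps most likely to fail:

1. Step 10 (key annulation). What may go wrong: alkylation of the hindered trione enolate through oxygen instead of carbon, followed by ring closure onto a ring carbonyl, or attack of the ylide on the C11 carbonyl instead of the side-chain ketone. Fallback, setting out from 15 and returning at 18: the two bonds are made in separate known operations. C-Allylation of 15 with allyl bromide and Cs2CO3 gives the 8α-allyl trione F1 (any O-allyl enol ether is converged by Claisen rearrangement on warming). Chemoselective Wittig methylenation of the unhindered side-chain ketone with Ph3P=CH2 gives the methylene compound F2. Ring-closing metathesis with the second-generation Grubbs catalyst then closes ring D to 18 with loss of ethene.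

2. Step 9 (Michael addition). What may go wrong: slow addition at the fully substituted C9, with competing tautomerization of the acylquinone toward an aromatic enone (loss of the C5 stereocenter) or 1,2-addition to a carbonyl. Fallback, setting out from 12 and returning at 18: Diels–Alder cycloaddition of 12 with commercial myrcene (ZnCl2, CH2Cl2, 0 °C → rt) at the acyl-activated C8=C9 bond. It should occur on the α-face and with the para orientation imposed by the C7 and C14 carbonyls (the diene CH2 next to its substituted carbon bonds to C9). This gives 18 directly without 15 or 17 and makes no further compound (F0).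

3. Step 12 (reduction that prepares the ring contraction). What may go wrong: loss of chemoselectivity in hydride delivery (reduction of the ring C enedione), or premature retro-aldol opening followed by over-reduction of the liberated aldehyde. Fallback, setting out from 18 and returning at 22: a Wolff ring contraction. Trifluoroacetylation of the C6 lithium enolate (LiN(SiMe3)2, CF3CO2CH2CF3, THF, −78 °C) gives the 6-trifluoroacetyl ketone F3. Detrifluoroacetylative diazo transfer (MsN3, Et3N, MeCN) gives the 6-diazo-7-ketone F4. Wolff rearrangement (PhCO2Ag, Et3N, PhSH, THF), in which C8 migrates to C6 and the ketene is trapped by the thiol, gives the ring-contracted S-phenyl thioester F5. Fukuyama reduction (Et3SiH, Pd/C, acetone) then gives 22.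

Further compounds
F0 | step 9 | none | none
F1 | step 10 | 8α-allyl-12-methoxy-9α-(6-methyl-2-oxohept-5-en-1-yl)abiet-12-ene-7,11,14-trione | CC(C)C=1C(=O)[C@]2(CC=C)[C@](CC(=O)CCC=C(C)C)(C(=O)C1OC)[C@@]1(C)CCCC(C)(C)[C@@H]1CC2=O
F2 | step 10 | 8α-allyl-12-methoxy-9α-(6-methyl-2-methylenehept-5-en-1-yl)abiet-12-ene-7,11,14-trione | CC(C)C=1C(=O)[C@]2(CC=C)[C@](CC(=C)CCC=C(C)C)(C(=O)C1OC)[C@@]1(C)CCCC(C)(C)[C@@H]1CC2=O
F3 | step 12 | 6-trifluoroacetyl derivative of 18 (enol form) | CC(C)C=1C(=O)[C@@]23CC=C(CCC=C(C)C)C[C@@]3(C(=O)C1OC)[C@@]1(C)CCCC(C)(C)[C@@H]1C(=C(O)C(F)(F)F)C2=O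
F4 | step 12 | 6-diazo derivative of 18 | CC(C)C=1C(=O)[C@@]23CC=C(CCC=C(C)C)C[C@@]3(C(=O)C1OC)[C@@]1(C)CCCC(C)(C)[C@@H]1C(=[N+]=[N-])C2=O
F5 | step 12 | ring-contracted S-phenyl thioester (22 with C(=O)SPh in place of the formyl group) | CC(C)=CCCC1=CC[C@@]23C(=O)C(C(C)C)=C(OC)C(=O)[C@]2(C1)[C@@]1(C)CCCC(C)(C)[C@@H]1[C@H]3C(=O)Sc1ccccc1
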